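Substrate and product add up to the charge: the south run ends at 99.7%. So you can describe a run by one conversion x, the mean of what the two readings say. Let u = 1 − x be the fraction of substrate left and e the partner charged per substrate charged. If one partner goes per substrate, which is my assumption, the integrated second-order law gives a clock, G = ln[(e − x)/(e·u)]/(e − 1), that climbs evenly with time.

| flask | substrate | partner | remark | time |
|---|---|---|---|---|
| north-east | 19 mM | 12 mM | run made earlier |  |
| west | 19 mM | 21 mM | run made earlier |  |
| south | 19 mM | 25 mM | run made earlier |  |
| Thursday's | 19 mM | 28.5 mM |  | 2.0 min |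
| Monday's | 19 mM | 15.0 mM |  | 1.0 min |

| run | time / s | product / % | substrate / % |
|---|---|---|---|
| north-east | 10.0 | 6.7 | 93.9 |
| north-east | 15.0 | 7.2 | 91.6 |
| north-east | 30.0 | 13.0 | 86.2 |
| north-east | 40.0 | 16.3 | 83.3 |
| north-east | 60.0 | 21.5 | 77.8 |
| west | 12.0 | 12.6 | 88.0 |
| west | 25.0 | 19.8 | 79.1 |
| west | 40.0 | 27.0 | 72.3 |
| west | 50.0 | 30.9 | 68.6 |
| west | 60.0 | 34.4 | 65.8 |
| south | 10.0 | 12.6 | 88.2 |
| south | 15.0 | 16.3 | 83.9 |
| south | 30.0 | 27.2 | 74.1 |
| south | 40.0 | 32.1 | 68.7 |
| south | 60.0 | 40.2 | 59.5 |

(scatter of a reading: 0.5 percentage points)

- the analysis behind the earlier runs scatters by 0.5 percentage points, standard deviation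
- a reading or a percentage of product counts all its forms, free or not

1. which of the two ends with the higher amount of product, in percent of the substrate charged ("neither" if they lie within 2 percentage points) (Thursday's / Monday's / neither)
2. product at the end, in percent of the substrate charged, Thursday's
3. product at the end, in percent of the substrate charged, Monday's

In the south run, with e = 1.32, G reads 0.263 at 30.0 s and 0.476 at 60.0 s. The clock rate, the climb of G per unit time at this substrate charge, reads 0.426 min⁻¹. The line back to zero leaves a head start of 7.11 s, a reading of a faster opening. These two give 21.6% and 35.1% at the last readings of the north-east and west runs, where product reads 21.5% and 34.4%.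

Now turn the question round. Thursday's, with e = 1.50, reaches G = 0.902, so my x is 63.1%. Monday's, with e = 0.789 and partner as limiting reagent, reaches 0.476, so x is 26.4%. In my law x rises with both G and e, so for the opposite outcome Monday's would have to lead in at least one of them, and it leads in neither: Thursday's clock reads twice Monday's, and Thursday's e is larger. I commit to Thursday's, by 37 percentage points against a margin of 2 points.

The forecast said Thursday's, with 58% and 26%, the first “less certain because tight binding is assumed”.

The flask gives 62.7% for Thursday's and 26.3% for Monday's, so Thursday's.

    partner ⇌ dormant form (K = 0.550, k = 0.0220 s⁻¹)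
    crystals ⇌ product, rate k2*(cs2 - [product]) while solid is left; crystals form when [product] > cs2 (solubility = 3.50 mM, k = 0.670 s⁻¹)
    substrate + partner → product (k = 0.580 L mol⁻¹ s⁻¹)

In Thursday's, partner and dormant form relax with a half-life of 0.186 min, shorter than the 30.0 s where the clock rate's stretch began. At 1.00 min the clock rate gives Thursday's 44.7%, and the flask holds 44.7% product.

Take the neighbour with 76 mM of substrate, otherwise Thursday's: e = 0.375, and the clock rate, scaled with the substrate charge, becomes 1.70 min⁻¹, which gives x = 34.9%. The computed result is 34.0%, with partner down to 4.94% of its own charge.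

The numbers in the tables were generated by integration from invented constants; scatter was added.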